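**Strategy.** The two rings of pseudoaspidin are identical. In each ring (C1 butanoyl, C2 OH, C3 bridge CH2, C4 OH, C5 CH3, C6 OCH3) the C2 hydroxyl lies ortho to the C1 ketone, and the other ortho position, C6, is blocked by methoxy. The route therefore disconnects both C2–O bonds last. A ruthenium-catalysed, ketone-directed C–H hydroxylation acts on the only aromatic C–H of each ring of a diarylmethane diacetate and installs both chelated phenols in one operation. The precursor, bis(2-acetoxy-5-butanoyl-4-methoxy-3-methylphenyl)methane, comes from 2-methylresorcinol by acylation, benzyl-controlled O-methylation, formaldehyde bridging and acetylation. Mild methanolysis of the acetates ends the synthesis.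

Key step: step 7

Step 1
Reactants: 1 2-methylresorcinol; 2 butanoic acid
Product: 3 1-(2,4-dihydroxy-3-methylphenyl)butan-1-one
Conditions: BF3·OEt2 (neat, as solvent), 90 °C; then aq. NaOAc
Reagents that add atoms: none
Why: Nencki-type Friedel–Crafts C-acylation, in which BF3 activates the acid, the two ring positions ortho/para to the hydroxyls are equivalent by symmetry, and the boron-chelated ortho-hydroxy ketone that forms is deactivated toward a second acylation.

Step 2
Reactants: 3 1-(2,4-dihydroxy-3-methylphenyl)butan-1-one
Product: 4 1-[4-(benzyloxy)-2-hydroxy-3-methylphenyl]butan-1-one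
Conditions: BnBr (1.05 equiv), K2CO3, acetone, reflux
Reagents that add atoms: benzyl bromide, BrCc1ccccc1
Why: Williamson ether synthesis, selective because K2CO3 in acetone ionises only the free hydroxyl para to the ketone while the ortho hydroxyl is held in a hydrogen bond to the carbonyl and is flanked by methyl and acyl groups.

Step 3
Reactants: 4 1-[4-(benzyloxy)-2-hydroxy-3-methylphenyl]butan-1-one
Product: 5 1-[4-(benzyloxy)-2-methoxy-3-methylphenyl]butan-1-one
Conditions: MeI (3 equiv), K2CO3, DMF, 50 °C
Reagents that add atoms: iodomethane, CI
Why: Williamson methylation under more forcing conditions (polar aprotic solvent, excess of a small electrophile) should alkylate the hydrogen-bonded phenol, the only acidic site left.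

Step 4
Reactants: 5 1-[4-(benzyloxy)-2-methoxy-3-methylphenyl]butan-1-one
Product: 6 1-(4-hydroxy-2-methoxy-3-methylphenyl)butan-1-one
Conditions: H2 (1 atm), 10% Pd/C, EtOAc, rt
Reagents that add atoms: none
Why: Catalytic hydrogenolysis of the benzyl aryl ether is much faster than reduction of the donor-conjugated aryl ketone, so stopping after one equivalent of H2 should free the para phenol cleanly.

Step 5
Reactants: 6 1-(4-hydroxy-2-methoxy-3-methylphenyl)butan-1-one (two molecules); 7 formaldehyde
Product: 9 bis(5-butanoyl-2-hydroxy-4-methoxy-3-methylphenyl)methane, via hydroxymethyl phenol 8 (not isolated)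
Conditions: 37% aq. CH2O (0.5 equiv, added slowly), H2SO4 (cat.), AcOH, 70 °C
Reagents that add atoms: none
Why: Acid-catalysed phenol–formaldehyde condensation (hydroxymethylation, then Friedel–Crafts benzylation through the ortho-hydroxybenzyl cation) should give a single diarylmethane without oligomers, because the carbon ortho to the hydroxyl and para to the methoxy group is the only nucleophilic ring site, the other free carbon lying ortho to the acyl group.

Step 6
Reactants: 9 bis(5-butanoyl-2-hydroxy-4-methoxy-3-methylphenyl)methane
Product: 10 bis(2-acetoxy-5-butanoyl-4-methoxy-3-methylphenyl)methane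
Conditions: Ac2O, pyridine, DMAP (cat.), CH2Cl2, rt
Reagents that add atoms: acetic anhydride, CC(=O)OC(C)=O
Why: DMAP-catalysed O-acetylation caps both phenols as acetates, which carry no oxidisable C–H next to oxygen, tolerate CF3CO2H and leave later under mild methanolysis.

Step 7
Reactants: 10 bis(2-acetoxy-5-butanoyl-4-methoxy-3-methylphenyl)methane
Product: 12 bis(2-acetoxy-5-butanoyl-6-hydroxy-4-methoxy-3-methylphenyl)methane (pseudoaspidin di-O-acetate), via bis(trifluoroacetate) 11 (not isolated)
Conditions: [RuCl2(p-cymene)]2 (10 mol %), K2S2O8 (5 equiv), CF3CO2H/(CF3CO)2O (4:1), 80 °C; then H2O, aq. NaHCO3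
Reagents that add atoms: trifluoroacetic acid, OC(=O)C(F)(F)F
Why: Proposed new method: the butanoyl oxygen binds cationic divalent ruthenium and trifluoroacetate-assisted deprotonation of the adjacent C2–H gives a five-membered ruthenacycle, which K2S2O8 oxidises to tetravalent ruthenium; C–O reductive elimination then gives the aryl trifluoroacetate 11, hydrolysed on aqueous work-up to the hydrogen-bonded phenol, the sequence running once on each ring. The closest known reaction type is the ruthenium- or palladium-catalysed ketone-directed ortho C–H hydroxylation of aryl alkyl ketones in CF3CO2H/(CF3CO)2O, which has not been shown for a C–H wedged between the directing acyl group and a second ortho substituent, nor beside a diarylmethane CH2. No ring is closed and no stereocentre is formed. The selectivity needed is aromatic C2–H over the doubly benzylic CH2 and the C–H alpha to each ketone; it is secured because chelation through the carbonyl oxygen reaches only C2, C6 being occupied by OCH3, which also turns the carbonyl oxygen toward C2. The C4 acetates and the acyl groups lower the electron density of the rings against single-electron oxidation, and each new oxygen stays masked as an electron-poor trifluoroacetate until work-up. Any acetate exchanged for trifluoroacetate in the acidic medium would converge on the same target in the next step.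

Step 8
Reactants: 12 bis(2-acetoxy-5-butanoyl-6-hydroxy-4-methoxy-3-methylphenyl)methane
Product: 13 pseudoaspidin
Conditions: K2CO3 (3 equiv), MeOH, 0 °C to rt, Ar; then 1 M HCl
Reagents that add atoms: none
Why: Carbonate-promoted transesterification (Zemplén-type methanolysis) should cleave the two aryl acetates, whose phenoxide leaving groups make them far more labile than the ketones, methyl ethers or the bridge, and acidification returns the tetraphenol.

**Compound list**
1 | 2-methylresorcinol (2-methylbenzene-1,3-diol) | Cc1c(O)cccc1O | starting material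
2 | butanoic acid | CCCC(=O)O | starting material
3 | 1-(2,4-dihydroxy-3-methylphenyl)butan-1-one | CCCC(=O)c1ccc(O)c(C)c1O | intermediate
4 | 1-[4-(benzyloxy)-2-hydroxy-3-methylphenyl]butan-1-one | CCCC(=O)c1ccc(OCc2ccccc2)c(C)c1O | intermediate
5 | 1-[4-(benzyloxy)-2-methoxy-3-methylphenyl]butan-1-one | CCCC(=O)c1ccc(OCc2ccccc2)c(C)c1OC | intermediate
6 | 1-(4-hydroxy-2-methoxy-3-methylphenyl)butan-1-one | CCCC(=O)c1ccc(O)c(C)c1OC | intermediate
7 | formaldehyde | C=O | starting material
8 | 1-[4-hydroxy-5-(hydroxymethyl)-2-methoxy-3-methylphenyl]butan-1-one | CCCC(=O)c1cc(CO)c(O)c(C)c1OC | intermediate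
9 | bis(5-butanoyl-2-hydroxy-4-methoxy-3-methylphenyl)methane | CCCC(=O)c1cc(Cc2cc(C(=O)CCC)c(OC)c(C)c2O)c(O)c(C)c1OC | intermediate
10 | bis(2-acetoxy-5-butanoyl-4-methoxy-3-methylphenyl)methane | CCCC(=O)c1cc(Cc2cc(C(=O)CCC)c(OC)c(C)c2OC(C)=O)c(OC(C)=O)c(C)c1OC | intermediate
11 | bis[2-acetoxy-5-butanoyl-4-methoxy-3-methyl-6-(trifluoroacetoxy)phenyl]methane | CCCC(=O)c1c(OC(=O)C(F)(F)F)c(Cc2c(OC(=O)C(F)(F)F)c(C(=O)CCC)c(OC)c(C)c2OC(C)=O)c(OC(C)=O)c(C)c1OC | intermediate
12 | bis(2-acetoxy-5-butanoyl-6-hydroxy-4-methoxy-3-methylphenyl)methane (pseudoaspidin di-O-acetate) | CCCC(=O)c1c(O)c(Cc2c(O)c(C(=O)CCC)c(OC)c(C)c2OC(C)=O)c(OC(C)=O)c(C)c1OC | intermediate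
13 | pseudoaspidin, bis(3-butanoyl-2,6-dihydroxy-4-methoxy-5-methylphenyl)methane | CCCC(=O)c1c(O)c(Cc2c(O)c(C)c(OC)c(C(=O)CCC)c2O)c(O)c(C)c1OC | target

**Total step count:** 8. **Longest linear sequence:** 8 steps (from 2-methylresorcinol; two molecules of 6 are joined in step 5).

**Steps most likely to fail**

1. Step 7. Cyclometalation at a C–H flanked by the acyl group and the benzylic CH2 may be too slow, so that persulfate oxidation of the diarylmethane CH2 or acidolytic loss of the acetates outruns C–O bond formation. The fallback uses known chemistry: the oxygenation is moved to the monomer, where the C–H ortho to the ketone has a hydrogen neighbour (the established substrate class), and the bridge is formed last. Setting out from 6, acetylation (Ac2O, pyridine, DMAP) would give 4-butanoyl-3-methoxy-2-methylphenyl acetate F1. Ketone-directed ortho hydroxylation under established conditions ([RuCl2(p-cymene)]2, K2S2O8, CF3CO2H/(CF3CO)2O, 80 °C) would pass through 4-butanoyl-3-methoxy-2-methyl-5-(trifluoroacetoxy)phenyl acetate F2, hydrolysed on work-up to 4-butanoyl-5-hydroxy-3-methoxy-2-methylphenyl acetate F3. Methanolysis (K2CO3, MeOH, then HCl) would release 1-(4,6-dihydroxy-2-methoxy-3-methylphenyl)butan-1-one F4. Base-mediated condensation of two molecules of F4 with formaldehyde 7 (0.5 equiv, aq. NaOH, 0 °C to rt, then HCl), the classical way to methylene-bridged acylphloroglucinols, would proceed at the only free ring carbon via 1-[4,6-dihydroxy-5-(hydroxymethyl)-2-methoxy-3-methylphenyl]butan-1-one F5 and rejoin the route at the target 13.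

2. Step 5. The para acyl group lowers the nucleophilicity of the phenol, so the condensation may stall at the hydroxymethyl stage, or formaldehyde may be diverted into acid-catalysed aldol reaction at the carbon alpha to the ketone. The fallback separates electrophile formation from coupling. Setting out from 6, a phenolic Mannich reaction (formaldehyde 7, aq. Me2NH, EtOH, reflux) would give 1-{5-[(dimethylamino)methyl]-4-hydroxy-2-methoxy-3-methylphenyl}butan-1-one F6. Heating F6 with one further equivalent of 6 in AcOH at 100 °C would expel dimethylamine to form an ortho-quinone methide (or its protonated form), which is captured at the same ring carbon of 6, returning to the route at 9.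

3. Step 4. Over-reduction of the aryl ketone (to the benzylic alcohol or the methylene compound) may accompany O-debenzylation. The fallback replaces reductive unmasking by allyl transfer. Setting out from 3, allyl bromide/K2CO3 in refluxing acetone would give 1-[4-(allyloxy)-2-hydroxy-3-methylphenyl]butan-1-one F7. MeI/K2CO3 in DMF would give 1-[4-(allyloxy)-2-methoxy-3-methylphenyl]butan-1-one F8. Tsuji–Trost deallylation with Pd(PPh3)4 (catalytic, zerovalent palladium) and morpholine in THF at rt would return to the route at 6.

**Further compounds**
F1 | step 7 | 4-butanoyl-3-methoxy-2-methylphenyl acetate | CCCC(=O)c1ccc(OC(C)=O)c(C)c1OC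
F2 | step 7 | 4-butanoyl-3-methoxy-2-methyl-5-(trifluoroacetoxy)phenyl acetate | CCCC(=O)c1c(OC(=O)C(F)(F)F)cc(OC(C)=O)c(C)c1OC
F3 | step 7 | 4-butanoyl-5-hydroxy-3-methoxy-2-methylphenyl acetate | CCCC(=O)c1c(O)cc(OC(C)=O)c(C)c1OC
F4 | step 7 | 1-(4,6-dihydroxy-2-methoxy-3-methylphenyl)butan-1-one | CCCC(=O)c1c(O)cc(O)c(C)c1OC
F5 | step 7 | 1-[4,6-dihydroxy-5-(hydroxymethyl)-2-methoxy-3-methylphenyl]butan-1-one | CCCC(=O)c1c(O)c(CO)c(O)c(C)c1OC
F6 | step 5 | 1-{5-[(dimethylamino)methyl]-4-hydroxy-2-methoxy-3-methylphenyl}butan-1-one | CCCC(=O)c1cc(CN(C)C)c(O)c(C)c1OC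
F7 | step 4 | 1-[4-(allyloxy)-2-hydroxy-3-methylphenyl]butan-1-one | CCCC(=O)c1ccc(OCC=C)c(C)c1O
F8 | step 4 | 1-[4-(allyloxy)-2-methoxy-3-methylphenyl]butan-1-one | CCCC(=O)c1ccc(OCC=C)c(C)c1OC
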